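Late in the delta run D fell slowly: with λ = ln(charged D / D left), λ climbed at 0.902 /h up to the first reading, but between the readings at 0.833 h and 2.50 h it climbed at 0.355 /h, less than that. So I counted by factors of time, not hours: 0.538 of λ per unit of ln t. D and E give L over the catalyst J, with G also charged.

| flask | D | E | G | J | remark | time |
|---|---|---|---|---|---|---|
| epsilon | 0.20 M | 0.69 equiv | 5 equiv | 0.5 mol% | run made earlier |  |
| delta | 0.20 M | 10 equiv | 5 equiv | 0.5 mol% | run made earlier |  |
| eta | 0.075 M | 2 equiv | 5 equiv | 0.5 mol% | run made earlier |  |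
| noon | 0.20 M | 0.500 equiv | 5.00 equiv | 0.5 mol% |  | 5.0 h |
| autumn | 0.20 M | 2.00 equiv | 5.00 equiv | 0.5 mol% |  | 5.0 h |
| dusk | 0.050 M | 2.00 equiv | 5.00 equiv | 0.25 mol% |  | 5.0 h |
| midnight | 0.20 M | 2.00 equiv | 5.00 equiv | 0.3 mol% |  | 5.0 h |
| summer | 0.060 M | 2.00 equiv | 5.00 equiv | 0.5 mol% |  | 5.0 h |
| winter | 0.20 M | 8.00 equiv | 5.00 equiv | 0.5 mol% |  | 5.0 h |

- epsilon (time / h: L / %, D / %): 0.200: 2.5, 100.7; 0.333: 0.5, 98.8; 0.500: 2.4, 96.1; 0.833: 4.7, 94.1; 1.50: 6.6, 95.8; 2.50: 7.1, 92.0
- delta (time / h: L / %, D / %): 0.200: 15.9, 83.5; 0.333: 24.8, 77.1; 0.500: 32.7, 68.4; 0.833: 43.8, 55.3; 1.50: 59.0, 40.0; 2.50: 68.3, 30.6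
- eta (time / h: L / %, D / %): 0.200: 0.3, 98.2; 0.417: 0, 99.1; 0.667: 2.7, 98.3; 1.33: 3.0, 96.8; 2.50: 4.2, 95.9

(each reading ± 1 percentage point)

1. ranking by amount of L, in percent of the D charged, from high to low, at 5.0 h (noon / autumn / dusk / midnight / summer / winter)
2. the amount of L, in percent of the D charged of the flask you put first, at 5.0 h
3. the amount of L, in percent of the D charged of the flask you put last, at 5.0 h

Taking the loss of D as pseudo-first-order, I carried the dose w, which is λ per molar of charged E, at the asked time on delta's J. Delta's last reading stepped on to 5.0 h gave 0.779 /M. I took the dose to follow charged J molarity times time, so a flask stands on delta's clock at τ, its time scaled by its J over delta's. Eta's last reading has τ = 0.938 h; stepping from delta's reading at 0.833 h gave 4.80 % of L, against 4.2 % read, with a scatter of 1 percentage point.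

Winter has delta's J, so my dose times its 1.60 M of E gave 71.2 % of L. Dusk, at τ = 0.625 h, stepped from delta's reading at 0.500 h, gave 2.47 %.

The forecast, holding that “the catalyst is dying rather than the product inhibiting”, ranked winter > autumn > midnight > noon > summer > dusk, with 72 % (62 % to 82 %) for winter and 2.4 % (1.2 % to 4.2 %) for dusk.

The flasks ran winter > autumn > midnight > noon > summer > dusk: winter gave 72.4 % and dusk 2.39 %.

    D + E + J → J + L (k = 8.40 /M²/min)
    G + E + J → J + Q (k = 1.20 /M²/min)
    2 J → X (k = 8.30 /M/min)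

At 5.00 h winter held 16.7 % of its charged catalyst as J and 83.3 % as X. Autumn also has delta's J, and my dose times its 0.400 M of E gives 26.8 %; autumn gave 27.0 %.

All runs come from a simulation with made-up constants, and the scatter is random.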